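**Strategy.** Both end rings come from one enantiopure hydroxy ketone and are joined to crocetin dialdehyde by two Julia–Kocienski olefinations (C7=C8, C7'=C8'). Each cyclohexanone is made from a δ-lactone: in a 5-substituted mevalonolactone the ring carbonyl C3 is the lactone carbonyl and C7 its alkoxy carbon, while C2 lies α to a tert-butyl ester on the gem-dimethyl carbon C1. A lactone Dieckmann condensation joins C2 to C3, so the oxane becomes the carbocycle of ring A (and of ring B) and the C7 hydroxyl is set free as the olefination handle. The step exploits the 1,4-relation of C3 and C7 across ring A: the oxygen on C7 is the leaving group at C3.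

Key step: step 7

Remark: carotenoid numbering is used (ring C1–C6, chain from C7, primes for ring B). The polyene is all-E, ring A is (5S,6S) and ring B is (5'R,6'S), so the rings are C5 epimers with the same C6 configuration. Crocetin dialdehyde is taken as purchasable.

Step 1
Reactants: 1 3,3-dimethylglutaric anhydride
Product: 2 5-tert-butoxy-3,3-dimethyl-5-oxopentanoic acid
Conditions: t-BuOH, DMAP (cat.), toluene, 100 °C
Reagents that add atoms: tert-butanol CC(C)(C)O
Why: DMAP-catalysed alcoholysis of the symmetric cyclic anhydride gives the half ester and so tells the two arms apart (the tert-butyl arm will carry C2, the acid arm C6 and C7).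

Step 2
Reactants: 2 5-tert-butoxy-3,3-dimethyl-5-oxopentanoic acid; 3 (S)-4-benzyl-1,3-oxazolidin-2-one
Product: 4 tert-butyl 5-[(4S)-4-benzyl-2-oxo-1,3-oxazolidin-3-yl]-3,3-dimethyl-5-oxopentanoate
Conditions: PivCl, Et3N, THF, −20 °C; then LiCl, 3, 0 °C to rt
Reagents that add atoms: none
Why: N-acylation of the oxazolidinone auxiliary through the mixed pivalic anhydride, in which only the free acid arm can react.

Step 3
Reactants: 4 the N-acyl oxazolidinone; 5 acetaldehyde
Product: 6 tert-butyl (4S,5R)-4-[(4S)-4-benzyl-2-oxo-1,3-oxazolidine-3-carbonyl]-5-hydroxy-3,3-dimethylhexanoate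
Conditions: Bu2BOTf, i-Pr2NEt, CH2Cl2, −78 °C to 0 °C; then pH 7 buffer, MeOH, H2O2
Reagents that add atoms: none
Why: Evans syn-aldol reaction, in which the Z boron enolate reacts through a Zimmerman–Traxler chair on the face away from the benzyl group and so sets the future C6; the carbinol centre is given up again in step 5.

Step 4
Reactants: 6 the aldol adduct
Product: 7 tert-butyl (4R,5R)-5-hydroxy-4-(hydroxymethyl)-3,3-dimethylhexanoate
Conditions: LiBH4, MeOH (1 equiv), THF, 0 °C
Reagents that add atoms: none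
Why: Reductive cleavage of the activated imide by LiBH4 gives the primary alcohol (future C7) and leaves the hindered tert-butyl ester, with recovery of the auxiliary.

Step 5
Reactants: 7 the 1,3-diol
Product: 8 tert-butyl (4R)-4-(hydroxymethyl)-3,3-dimethyl-5-oxohexanoate
Conditions: NaOCl (aq), AcOH, 0 °C to rt
Reagents that add atoms: none
Why: Stevens oxidation, in which hypochlorite in acetic acid should oxidise the secondary alcohol of a 1,3-diol in preference to the primary one; the acidic medium avoids epimerisation at C6.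

Step 6
Reactants: 8 the hydroxy methyl ketone; 9 ethyl acetate
Product: 11 tert-butyl 3-[(3R,4S)-4-hydroxy-4-methyl-6-oxooxan-3-yl]-3-methylbutanoate, via hydroxy diester 10 (not isolated)
Conditions: LiN(SiMe3)2, EtOAc, THF, −78 °C; then 8, −78 °C to −20 °C; AcOH; then PPTS (cat.), CH2Cl2, rt
Reagents that add atoms: none
Why: Aldol addition of the lithium enolate of ethyl acetate to the methyl ketone anti to the bulky C1 side chain on C6 (the Felkin–Anh model and the C7 lithium alkoxide chelate predict the same sense) should set C5 as S, after which the primary alcohol lactonises on the ethyl ester.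

Step 7
Reactants: 11 the (3R,4S)-hydroxy lactone
Product: 12 tert-butyl (3R,4S)-4-hydroxy-3-(hydroxymethyl)-2,2,4-trimethyl-6-oxocyclohexane-1-carboxylate (C1 epimers and enol)
Conditions: LiN(SiMe3)2 (3.5 equiv), THF, −78 °C to −10 °C; AcOH
Reagents that add atoms: none
Why: LiN(SiMe3)2 first makes the lithium alkoxide of the tertiary hydroxyl and then, reversibly, the tert-butyl ester enolate at C2, which adds to the lactone carbonyl C3; the bridged hemiketal alkoxide (a 2-oxabicyclo[2.2.2]octane) collapses by cleavage of the C3–O(C7) bond to the cyclohexanone and the C7 alkoxide, and deprotonation of the new β-keto ester pulls the equilibrium over. The closest known reaction is the Dieckmann condensation (intramolecular Claisen acylation), here with a lactone as the acyl donor, so the oxane ring is exchanged for the carbocycle. The six-membered carbocycle closes in a 6-exo-trig mode at the lactone carbonyl through a boat-like transition state. No stereocentre is made: C5 and C6 are carried over unchanged and the epimerisable C2 is removed in step 8. The step needs C2-to-C3 acylation rather than attack of a lactone C4 enolate on the other ester or retro-aldol cleavage at C5; the tert-butyl ester is a poor acyl acceptor, only the C2–C3 product gives a stabilised β-keto ester enolate, a C4 enolate next to the C5 alkoxide is disfavoured, and the lithium aldolate is kept at or below −10 °C.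

Step 8
Reactants: 12 the β-keto ester
Product: 14 (3S,4R)-3-hydroxy-4-(hydroxymethyl)-3,5,5-trimethylcyclohexan-1-one, via β-keto acid 13 (not isolated)
Conditions: Me3SiOTf, 2,6-lutidine, CH2Cl2, 0 °C; then MeOH, aq. citric acid, 35 °C
Reagents that add atoms: none
Why: The silyl triflate cleaves the tert-butyl ester with loss of isobutene while the hydroxyls are silylated in passing, and mild aqueous acid then frees the β-keto acid, which decarboxylates without dehydration of the tertiary β-hydroxy ketone.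

Step 9
Reactants: 14 the keto diol
Product: 15 (3S,4S)-3-hydroxy-3,5,5-trimethyl-4-{[(1-phenyl-1H-tetrazol-5-yl)sulfanyl]methyl}cyclohexan-1-one
Conditions: 1-phenyl-1H-tetrazole-5-thiol, PPh3, DIAD, THF, 0 °C to rt
Reagents that add atoms: 1-phenyl-1H-tetrazole-5-thiol Sc1nnnn1-c1ccccc1
Why: Mitsunobu thioetherification of the primary alcohol by the acidic thiol; the tertiary alcohol does not react.

Step 10
Reactants: 15 the sulfide
Product: 16 (3S,4S)-3-hydroxy-3,5,5-trimethyl-4-{[(1-phenyl-1H-tetrazol-5-yl)sulfonyl]methyl}cyclohexan-1-one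
Conditions: (NH4)6Mo7O24·4H2O (cat.), H2O2 (30%), EtOH, 0 °C to rt
Reagents that add atoms: hydrogen peroxide OO
Why: Molybdate-catalysed peroxide oxidation of the sulfide to the sulfone, which ketone and tertiary alcohol tolerate.

Step 11
Reactants: 16 the keto sulfone
Product: 17 (7S,8S)-7,9,9-trimethyl-8-{[(1-phenyl-1H-tetrazol-5-yl)sulfonyl]methyl}-1,4-dioxaspiro[4.5]decan-7-ol
Conditions: ethylene glycol, HC(OMe)3, p-TsOH (cat.), CH2Cl2, rt
Reagents that add atoms: ethylene glycol OCCO
Why: Acid-catalysed dioxolane formation with orthoformate as water scavenger masks the C3 ketone, so that the base of the olefination meets neither acidic α-hydrogens nor a β-hydroxy ketone able to undergo retro-aldol cleavage.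

Step 12
Reactants: 8 the hydroxy methyl ketone; 18 (triphenylphosphoranylidene)ketene
Product: 19 tert-butyl 3-methyl-3-[(3S)-4-methyl-6-oxo-3,6-dihydro-2H-pyran-3-yl]butanoate
Conditions: toluene, 110 °C
Reagents that add atoms: none
Why: The ketenylidene ylide is acylated by the primary hydroxyl to a stabilised ester ylide, which closes the unsaturated δ-lactone by intramolecular Wittig olefination of the methyl ketone without touching C6.

Step 13
Reactants: 19 the unsaturated lactone
Product: 20 tert-butyl 3-[(3R)-4,5-epoxy-4-methyl-6-oxooxan-3-yl]-3-methylbutanoate (epoxide oxygen trans to the side chain)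
Conditions: H2O2 (30%), NaOH (0.3 equiv), MeOH, 0 °C; then acidify to pH 3
Reagents that add atoms: hydrogen peroxide OO
Why: Weitz–Scheffer nucleophilic epoxidation, in which hydroperoxide adds to C5 anti to the pseudo-axial side chain on the neighbouring C6, so the C5–O bond forms on the lactone face opposite to that in 11.

Step 14
Reactants: 20 the epoxy lactone
Product: 21 tert-butyl 3-[(3R,4R)-4-hydroxy-4-methyl-6-oxooxan-3-yl]-3-methylbutanoate
Conditions: SmI2, HMPA, Me2NCH2CH2OH, THF, 0 °C
Reagents that add atoms: none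
Why: Electron transfer from SmI2 cleaves the Cα–O bond of the α,β-epoxy lactone and leaves the C5–O bond, which gives the β-hydroxy lactone with 5R configuration, the C5 epimer of 11.

Step 15
Reactants: 21 the (3R,4R)-hydroxy lactone
Product: 22 tert-butyl (3R,4R)-4-hydroxy-3-(hydroxymethyl)-2,2,4-trimethyl-6-oxocyclohexane-1-carboxylate (C1 epimers and enol)
Conditions: LiN(SiMe3)2 (3.5 equiv), THF, −78 °C to −10 °C; AcOH
Reagents that add atoms: none
Why: The same lactone Dieckmann condensation as in step 7 joins C2' to C3' and frees the C7' hydroxyl, with C5' and C6' carried over.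

Step 16
Reactants: 22 the β-keto ester
Product: 24 (3R,4R)-3-hydroxy-4-(hydroxymethyl)-3,5,5-trimethylcyclohexan-1-one, via β-keto acid 23 (not isolated)
Conditions: Me3SiOTf, 2,6-lutidine, CH2Cl2, 0 °C; then MeOH, aq. citric acid, 35 °C
Reagents that add atoms: none
Why: Silyl triflate cleavage of the tert-butyl ester and decarboxylation of the β-keto acid, as in step 8.

Step 17
Reactants: 24 the keto diol
Product: 25 (3R,4S)-3-hydroxy-3,5,5-trimethyl-4-{[(1-phenyl-1H-tetrazol-5-yl)sulfanyl]methyl}cyclohexan-1-one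
Conditions: 1-phenyl-1H-tetrazole-5-thiol, PPh3, DIAD, THF, 0 °C to rt
Reagents that add atoms: 1-phenyl-1H-tetrazole-5-thiol Sc1nnnn1-c1ccccc1
Why: Mitsunobu thioetherification of the primary alcohol, as in step 9.

Step 18
Reactants: 25 the sulfide
Product: 26 (3R,4S)-3-hydroxy-3,5,5-trimethyl-4-{[(1-phenyl-1H-tetrazol-5-yl)sulfonyl]methyl}cyclohexan-1-one
Conditions: (NH4)6Mo7O24·4H2O (cat.), H2O2 (30%), EtOH, 0 °C to rt
Reagents that add atoms: hydrogen peroxide OO
Why: Molybdate-catalysed oxidation of the sulfide to the sulfone, as in step 10.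

Step 19
Reactants: 26 the keto sulfone
Product: 27 (7R,8S)-7,9,9-trimethyl-8-{[(1-phenyl-1H-tetrazol-5-yl)sulfonyl]methyl}-1,4-dioxaspiro[4.5]decan-7-ol
Conditions: ethylene glycol, HC(OMe)3, p-TsOH (cat.), CH2Cl2, rt
Reagents that add atoms: ethylene glycol OCCO
Why: Dioxolane protection of the C3' ketone, as in step 11.

Step 20
Reactants: 17 the ring A sulfone; 28 crocetin dialdehyde (all-E-2,6,11,15-tetramethylhexadeca-2,4,6,8,10,12,14-heptaenedial)
Product: 29 (all-E)-17-[(7S,8S)-7-hydroxy-7,9,9-trimethyl-1,4-dioxaspiro[4.5]decan-8-yl]-2,6,11,15-tetramethylheptadeca-2,4,6,8,10,12,14,16-octaenal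
Conditions: KN(SiMe3)2 (2.1 equiv), DME, −78 °C; then 28 (3 equiv), −78 °C to rt
Reagents that add atoms: none
Why: Julia–Kocienski olefination, in which the metallated sulfone adds to one aldehyde group and Smiles rearrangement with loss of SO2 and the tetrazolate should give the E C7=C8 bond, the excess of dialdehyde keeping the reaction at mono-olefination.

Step 21
Reactants: 29 the C30 aldehyde; 27 the ring B sulfone
Product: 30 (5S,6S,5'R,6'S)-5,5'-dihydroxy-5,6,5',6'-tetrahydro-β,β-carotene-3,3'-dione bis(ethylene ketal)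
Conditions: 27 (1.5 equiv), KN(SiMe3)2, DME, −78 °C; then 29, −78 °C to rt
Reagents that add atoms: none
Why: A second Julia–Kocienski olefination forms the E C7'=C8' bond and completes the C40 skeleton with the two epimeric rings at defined ends.

Step 22
Reactants: 30 the bis-ketal
Product: 31 (5S,6S,5'R,6'S)-5,5'-dihydroxy-5,6,5',6'-tetrahydro-β,β-carotene-3,3'-dione
Conditions: PPTS, acetone–H2O (9:1), 40 °C, dark, argon
Reagents that add atoms: water O
Why: Mild acid hydrolysis of both dioxolanes frees the ketones, helped by relief of 1,3-diaxial strain in the ketals, under conditions meant to avoid dehydration of the β-hydroxy ketones and isomerisation of the polyene.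

**Compound list**

1 | 3,3-dimethylglutaric anhydride | O=C1CC(C)(C)CC(=O)O1 | starting material
2 | 5-tert-butoxy-3,3-dimethyl-5-oxopentanoic acid | CC(C)(C)OC(=O)CC(C)(C)CC(=O)O | intermediate
3 | (S)-4-benzyl-1,3-oxazolidin-2-one | O=C1N[C@@H](Cc2ccccc2)CO1 | starting material
4 | tert-butyl 5-[(4S)-4-benzyl-2-oxo-1,3-oxazolidin-3-yl]-3,3-dimethyl-5-oxopentanoate | CC(C)(C)OC(=O)CC(C)(C)CC(=O)N1[C@@H](Cc2ccccc2)COC1=O | intermediate
5 | acetaldehyde | CC=O | starting material
6 | tert-butyl (4S,5R)-4-[(4S)-4-benzyl-2-oxo-1,3-oxazolidine-3-carbonyl]-5-hydroxy-3,3-dimethylhexanoate | C[C@@H](O)[C@@H](C(=O)N1[C@@H](Cc2ccccc2)COC1=O)C(C)(C)CC(=O)OC(C)(C)C | intermediate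
7 | tert-butyl (4R,5R)-5-hydroxy-4-(hydroxymethyl)-3,3-dimethylhexanoate | C[C@@H](O)[C@@H](CO)C(C)(C)CC(=O)OC(C)(C)C | intermediate
8 | tert-butyl (4R)-4-(hydroxymethyl)-3,3-dimethyl-5-oxohexanoate | CC(=O)[C@@H](CO)C(C)(C)CC(=O)OC(C)(C)C | intermediate
9 | ethyl acetate | CCOC(C)=O | starting material
10 | 1-tert-butyl 7-ethyl (4R,5S)-5-hydroxy-4-(hydroxymethyl)-3,3,5-trimethylheptanedioate | CCOC(=O)C[C@](C)(O)[C@@H](CO)C(C)(C)CC(=O)OC(C)(C)C | intermediate
11 | tert-butyl 3-[(3R,4S)-4-hydroxy-4-methyl-6-oxooxan-3-yl]-3-methylbutanoate | O=C1C[C@](C)(O)[C@H](C(C)(C)CC(=O)OC(C)(C)C)CO1 | intermediate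
12 | tert-butyl (3R,4S)-4-hydroxy-3-(hydroxymethyl)-2,2,4-trimethyl-6-oxocyclohexane-1-carboxylate | OC[C@H]1C(C)(C)C(C(=O)OC(C)(C)C)C(=O)C[C@]1(C)O | intermediate
13 | (3R,4S)-4-hydroxy-3-(hydroxymethyl)-2,2,4-trimethyl-6-oxocyclohexane-1-carboxylic acid | OC[C@H]1C(C)(C)C(C(=O)O)C(=O)C[C@]1(C)O | intermediate
14 | (3S,4R)-3-hydroxy-4-(hydroxymethyl)-3,5,5-trimethylcyclohexan-1-one | OC[C@H]1C(C)(C)CC(=O)C[C@]1(C)O | intermediate
15 | (3S,4S)-3-hydroxy-3,5,5-trimethyl-4-{[(1-phenyl-1H-tetrazol-5-yl)sulfanyl]methyl}cyclohexan-1-one | c1ccccc1-n1nnnc1SC[C@H]1C(C)(C)CC(=O)C[C@]1(C)O | intermediate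
16 | (3S,4S)-3-hydroxy-3,5,5-trimethyl-4-{[(1-phenyl-1H-tetrazol-5-yl)sulfonyl]methyl}cyclohexan-1-one | c1ccccc1-n1nnnc1S(=O)(=O)C[C@H]1C(C)(C)CC(=O)C[C@]1(C)O | intermediate
17 | (7S,8S)-7,9,9-trimethyl-8-{[(1-phenyl-1H-tetrazol-5-yl)sulfonyl]methyl}-1,4-dioxaspiro[4.5]decan-7-ol | c1ccccc1-n1nnnc1S(=O)(=O)C[C@H]1C(C)(C)CC2(OCCO2)C[C@]1(C)O | intermediate
18 | (triphenylphosphoranylidene)ketene | O=C=C=P(c1ccccc1)(c1ccccc1)c1ccccc1 | starting material
19 | tert-butyl 3-methyl-3-[(3S)-4-methyl-6-oxo-3,6-dihydro-2H-pyran-3-yl]butanoate | O=C1C=C(C)[C@H](C(C)(C)CC(=O)OC(C)(C)C)CO1 | intermediate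
20 | tert-butyl 3-[(3R)-4,5-epoxy-4-methyl-6-oxooxan-3-yl]-3-methylbutanoate, epoxide trans to the side chain | O=C1[C@H]2O[C@@]2(C)[C@H](C(C)(C)CC(=O)OC(C)(C)C)CO1 | intermediate
21 | tert-butyl 3-[(3R,4R)-4-hydroxy-4-methyl-6-oxooxan-3-yl]-3-methylbutanoate | O=C1C[C@@](C)(O)[C@H](C(C)(C)CC(=O)OC(C)(C)C)CO1 | intermediate
22 | tert-butyl (3R,4R)-4-hydroxy-3-(hydroxymethyl)-2,2,4-trimethyl-6-oxocyclohexane-1-carboxylate | OC[C@H]1C(C)(C)C(C(=O)OC(C)(C)C)C(=O)C[C@@]1(C)O | intermediate
23 | (3R,4R)-4-hydroxy-3-(hydroxymethyl)-2,2,4-trimethyl-6-oxocyclohexane-1-carboxylic acid | OC[C@H]1C(C)(C)C(C(=O)O)C(=O)C[C@@]1(C)O | intermediate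
24 | (3R,4R)-3-hydroxy-4-(hydroxymethyl)-3,5,5-trimethylcyclohexan-1-one | OC[C@H]1C(C)(C)CC(=O)C[C@@]1(C)O | intermediate
25 | (3R,4S)-3-hydroxy-3,5,5-trimethyl-4-{[(1-phenyl-1H-tetrazol-5-yl)sulfanyl]methyl}cyclohexan-1-one | c1ccccc1-n1nnnc1SC[C@H]1C(C)(C)CC(=O)C[C@@]1(C)O | intermediate
26 | (3R,4S)-3-hydroxy-3,5,5-trimethyl-4-{[(1-phenyl-1H-tetrazol-5-yl)sulfonyl]methyl}cyclohexan-1-one | c1ccccc1-n1nnnc1S(=O)(=O)C[C@H]1C(C)(C)CC(=O)C[C@@]1(C)O | intermediate
27 | (7R,8S)-7,9,9-trimethyl-8-{[(1-phenyl-1H-tetrazol-5-yl)sulfonyl]methyl}-1,4-dioxaspiro[4.5]decan-7-ol | c1ccccc1-n1nnnc1S(=O)(=O)C[C@H]1C(C)(C)CC2(OCCO2)C[C@@]1(C)O | intermediate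
28 | crocetin dialdehyde | CC(/C=C/C=C(C)/C=O)=C\C=C\C=C(C)\C=C\C=C(C)\C=O | starting material
29 | (all-E)-17-[(7S,8S)-7-hydroxy-7,9,9-trimethyl-1,4-dioxaspiro[4.5]decan-8-yl]-2,6,11,15-tetramethylheptadeca-2,4,6,8,10,12,14,16-octaenal | CC(/C=C/C=C(C)/C=C/[C@H]1C(C)(C)CC2(OCCO2)C[C@]1(C)O)=C\C=C\C=C(C)\C=C\C=C(C)\C=O | intermediate
30 | (5S,6S,5'R,6'S)-5,5'-dihydroxy-5,6,5',6'-tetrahydro-β,β-carotene-3,3'-dione bis(ethylene ketal) | CC(/C=C/C=C(C)/C=C/[C@H]1C(C)(C)CC2(OCCO2)C[C@]1(C)O)=C\C=C\C=C(C)\C=C\C=C(C)\C=C\[C@H]1C(C)(C)CC2(OCCO2)C[C@@]1(C)O | intermediate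
31 | (5S,6S,5'R,6'S)-5,5'-dihydroxy-5,6,5',6'-tetrahydro-β,β-carotene-3,3'-dione | CC(/C=C/C=C(C)/C=C/[C@H]1C(C)(C)CC(=O)C[C@]1(C)O)=C\C=C\C=C(C)\C=C\C=C(C)\C=C\[C@H]1C(C)(C)CC(=O)C[C@@]1(C)O | target

**Count.** Total steps: 22. Longest linear sequence: 15 steps (steps 1–5, 12–19, 21 and 22).

**Steps most likely to fail**

Step 7 (and its twin, step 15). The lithium aldolate at C5 may undergo retro-aldol cleavage and re-addition, which would scramble C5. Deprotonation may also rest at the lactone C4, so that ring closure stalls. The fallback sets out from 11 (or from 21 in the ring B series). The lactone is opened with MeNH(OMe)·HCl and Me3Al to the Weinreb amide tert-butyl (4R,5S)-5-hydroxy-4-(hydroxymethyl)-7-[methoxy(methyl)amino]-3,3,5-trimethyl-7-oxoheptanoate F1. Treatment with LiN(i-Pr)2 (4 equiv) in THF at −78 °C then forms only the C2 ester enolate, because the amide α-hydrogens are less acidic. This enolate acylates at C3 through a chelated tetrahedral intermediate that does not revert, and the ketone appears only on work-up. The fallback comes back to the route at 12.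

Step 6. Enolate addition to the hindered ketone may show poor facial selectivity, or enolisation and loss of formaldehyde from the alkoxide of 8 may compete. The fallback sets C5 on the carbocycle and sets out from 24, which does not depend on step 6. Catalytic p-TsOH in CH2Cl2 dehydrates the tertiary β-hydroxy ketone to (4S)-4-(hydroxymethyl)-3,5,5-trimethylcyclohex-2-en-1-one F2. Weitz–Scheffer epoxidation (H2O2, NaOH, MeOH, 0 °C) anti to the hydroxymethyl group gives 5-(hydroxymethyl)-4,4,6-trimethyl-7-oxabicyclo[4.1.0]heptan-2-one F3, with the epoxide trans to CH2OH. Reductive opening of the Cα–O bond with SmI2 in THF–MeOH at −78 °C leaves the hydroxyl trans to C7. The fallback comes back at 14.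

Step 20 (and step 21). The hindered metallated sulfone may self-condense, E-selectivity with the conjugated aldehyde may be poor, or the bis-adduct may form. The fallback is a Wittig olefination and sets out from 14. I2, PPh3 and imidazole give (3S,4S)-3-hydroxy-4-(iodomethyl)-3,5,5-trimethylcyclohexan-1-one F4. Ketalisation as in step 11 gives (7S,8S)-8-(iodomethyl)-7,9,9-trimethyl-1,4-dioxaspiro[4.5]decan-7-ol F5. PPh3 in MeCN at 80 °C gives {[(7S,8S)-7-hydroxy-7,9,9-trimethyl-1,4-dioxaspiro[4.5]decan-8-yl]methyl}triphenylphosphonium iodide F6. The ylide (NaN(SiMe3)2, THF, −78 °C) is condensed with excess 28, and the 7Z/7E mixture is equilibrated to all-E with catalytic iodine. The fallback comes back at 29; the same sequence from 24 would serve ring B.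

**Further compounds**

F1 | step 7 | tert-butyl (4R,5S)-5-hydroxy-4-(hydroxymethyl)-7-[methoxy(methyl)amino]-3,3,5-trimethyl-7-oxoheptanoate | CON(C)C(=O)C[C@](C)(O)[C@@H](CO)C(C)(C)CC(=O)OC(C)(C)C
F2 | step 6 | (4S)-4-(hydroxymethyl)-3,5,5-trimethylcyclohex-2-en-1-one | OC[C@H]1C(C)(C)CC(=O)C=C1C
F3 | step 6 | 5-(hydroxymethyl)-4,4,6-trimethyl-7-oxabicyclo[4.1.0]heptan-2-one, epoxide trans to CH2OH | OC[C@H]1C(C)(C)CC(=O)[C@@H]2O[C@]12C
F4 | step 20 | (3S,4S)-3-hydroxy-4-(iodomethyl)-3,5,5-trimethylcyclohexan-1-one | IC[C@H]1C(C)(C)CC(=O)C[C@]1(C)O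
F5 | step 20 | (7S,8S)-8-(iodomethyl)-7,9,9-trimethyl-1,4-dioxaspiro[4.5]decan-7-ol | IC[C@H]1C(C)(C)CC2(OCCO2)C[C@]1(C)O
F6 | step 20 | {[(7S,8S)-7-hydroxy-7,9,9-trimethyl-1,4-dioxaspiro[4.5]decan-8-yl]methyl}triphenylphosphonium iodide | [I-].c1ccccc1[P+](c1ccccc1)(c1ccccc1)C[C@H]1C(C)(C)CC2(OCCO2)C[C@]1(C)O
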